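We start from a ratio, that of the exposure in blue to the exposure in grey, which comes to 5.71. By exposure we mean the partner concentration times the mean time a part of the substrate has spent in the flask. In a flask fed at a steady rate that mean time is, once the feed is over, the whole time less half the feed, and during the feed it is half the time so far.

| flask | substrate | partner | temperature | remark | time |
|---|---|---|---|---|---|
| autumn | 0.25 M (fed, over 12 h) | 0.49 M | 0 °C | run made earlier |  |
| winter | 0.25 M (fed, over 12 h) | 2 M | 11 °C | run made earlier |  |
| blue | 0.25 M | 2.50 M | 5 °C | everything together at the start | 20 h |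
| grey | 0.25 M (fed, over 12 h) | 0.625 M | 5 °C |  | 20 h |

- autumn (time / h: mono adduct / %, substrate / %): 1.50: 0, 13; 3.00: 0, 25; 5.00: 0, 41; 6.00: 0, 48; 8.00: 0, 67; 10.0: 2, 82
- winter (time / h: mono adduct / %, substrate / %): 0.833: 1, 10; 1.33: 1, 11; 2.00: 3, 17; 4.00: 6, 28; 6.00: 9, 38; 10.0: 12, 51

(scatter of a reading: 1.5 percentage points)

* the flask that ends with the higher amount of mono adduct, in percent of the substrate charged, or "neither" when 2 percentage points or less lies between them (blue / grey / neither)
* final mono adduct, as a percentage of the substrate charged, in blue
* final mono adduct, as a percentage of the substrate charged, in grey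

- percentages count the whole charge, also what has not yet gone in

Blue has an exposure of 50.0 M·h, and grey has 525 M·min. From the last reading of each earlier run, the loss of fed substrate per unit of exposure is as follows:

autumn: 0.00658 L mol⁻¹ h⁻¹, a weak reading, with a loss of 1.3 percentage points against a scatter of 1.5 points

winter: 0.0491 L mol⁻¹ h⁻¹

at the temperature of blue and grey, interpolated on a logarithmic scale: 0.0164 L mol⁻¹ h⁻¹

This makes the reacted substrate 56.0 % in blue and 13.4 % in grey. Grey then spends about 5.35 % of its partner, so we freeze the partner and treat the loss as pseudo-first-order.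

Winter's last reading has 0.371 of the reacted substrate standing as mono adduct, at an exposure of 600 M·min, close to grey's. We lend grey that share, which gives 4.96 % mono adduct.

Now we turn the question round. For grey to draw level, blue's share must fall to 0.0887, a quarter of winter's reading. We do not expect so deep a fall, and we put blue near winter's last mono adduct, 12 %.

The forecast gave 16 % for blue and 12 % for grey, which is above our grey, and it names the same winner: “Blue is ahead.”

The simulation gives 16.1 % in blue and 5.08 % in grey, so blue holds more.

    partner + mono adduct → bis adduct (k = 0.00670 L mol⁻¹ h⁻¹, Ea = 60.0 kJ mol⁻¹)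
    substrate + partner → other mono adduct (k = 0.00400 L mol⁻¹ h⁻¹, Ea = 80.0 kJ mol⁻¹)
    substrate + partner ⇌ mono adduct (K = 1.00 L mol⁻¹, k = 0.0180 L mol⁻¹ h⁻¹, Ea = 84.0 kJ mol⁻¹, ΔH = 35.0 kJ mol⁻¹)
    partner + other mono adduct → bis adduct (k = 0.00130 L mol⁻¹ h⁻¹, Ea = 65.0 kJ mol⁻¹)
    substrate + mono adduct → side product (k = 0.660 L mol⁻¹ h⁻¹, Ea = 53.0 kJ mol⁻¹)
    (constants at 5 °C)

Substrate left at the end of blue, 24.7 %, gives a loss per unit of exposure of 0.0280 L mol⁻¹ h⁻¹. Grey's exposure with this value gives 78.3 % substrate left, and grey held 77.4 % at the end. The neighbouring flask is grey with 2.5 M of partner, and its exposure is 35.0 M·h. The same reckoning gives 37.5 % substrate left in that neighbour, which held 38.8 % at the end, with mono adduct at 16.4 %.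

The earlier runs and the new flask come from a simulation from invented constants; the scatter is artificial.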